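**Plan**

Atom labels: pyrrole C1, C2(H), C3, N, C9a; azepine N–C5–C6–C7–C8–C9–C9a; ring B C9a–C9–C10(Et)–C11–C12–C1; fused lactone C11–O–C14(=O)–C13(Me)–C12; side lactone C18(O)–C19–C20(Me)–C21(=O)–O on C3.
Cuts, in retrosynthetic order: C13–H back to C13–Cl; the lactone O–C11 bond (retro-Baeyer–Villiger) to a cyclobutanone; C11–C14 and C12–C13 (retro-[2+2]) to methylchloroketene and a C11=C12 alkene, itself from a C12 ketone; N–C9a and N–C3 (tethered Paal–Knorr); C1–C2 (dione alkylation by a bromomethyl ketone); C1–C9a (Claisen), C8–C9 (malonate alkylation) and C9–C10 (Michael).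
Forward order: the side butyrolactone is taken from the chiral pool, ring B is closed by Claisen cyclisation, the two pieces are joined at C1–C2, azepine and pyrrole close in one operation, and last a cyclobutanone is fused to ring B and expanded by one oxygen atom to the second lactone.
Enabling feature: the ring-B lactone is cis-fused across C11–C12 with its ring oxygen on C11 and its α-carbon C13 on the pyrrole-bound C12. Without that oxygen it is the cyclobutanone a ketene forms with a C11=C12 alkene polarised by the nitrogen lone pair through C9a=C1 (C11 nucleophilic, C12 cation-stabilising).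
Stereochemistry: C10 from a catalytic asymmetric Michael addition, C9 by equilibration trans to C10, C18 from the D-glutamic acid pool, C20 by trans-selective enolate methylation, C11 and C12 by suprafacial ketene addition anti to the C10 ethyl group, C13 by convex-face protonation after dechlorination.

Key step: step 18

Assumption: the quinidine-derived primary amine catalyst is taken to deliver the 3S adduct 3; should the sense of induction prove opposite, the quinine-derived pseudo-enantiomer is used with no other change.
Remarks: azides 5 and 6 are of low molecular weight and are handled only in solution. The 1,3-diones 8, 9, 10, 19 and 20 are drawn as diketones although they are largely enolised.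

**Route**

Step 1
Reactants: 1 (E)-hex-3-en-2-one; 2 dimethyl malonate
Product: 3 dimethyl 2-[(3S)-5-oxohexan-3-yl]propanedioate
Conditions: 9-amino-9-deoxy-epi-quinidine (20 mol %), PhCO2H (40 mol %), 2 (2 equiv), THF, rt
Reagents that add atoms: none
Why: Organocatalytic asymmetric Michael addition in which the primary amine activates the enone as its iminium ion and the chiral ion pair steers the malonate to one enantioface, so the stereocentre that becomes C10 is set by the catalyst.

Step 2
Reactants: 4 1-bromo-4-chlorobutane
Product: 5 1-azido-4-chlorobutane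
Conditions: NaN3 (1.05 equiv), DMF, rt; kept as a solution
Reagents that add atoms: sodium azide, [Na+].[N-]=[N+]=[N-]
Why: SN2 substitution by azide is much faster at the C–Br than at the C–Cl terminus, so only the bromide should be displaced.

Step 3
Reactants: 5 1-azido-4-chlorobutane
Product: 6 1-azido-4-iodobutane
Conditions: NaI (3 equiv), acetone, reflux; kept as a solution
Reagents that add atoms: sodium iodide, [Na+].[I-]
Why: Finkelstein halide exchange driven by precipitation of NaCl gives the more reactive primary iodide without touching the azide.

Step 4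
Reactants: 3 dimethyl 2-[(3S)-5-oxohexan-3-yl]propanedioate; 6 1-azido-4-iodobutane
Product: 7 dimethyl 2-(4-azidobutyl)-2-[(3S)-5-oxohexan-3-yl]propanedioate
Conditions: NaH (1.1 equiv), DMF, 0 °C; then 6, rt to 50 °C
Reagents that add atoms: none
Why: Malonic ester alkylation: the malonate C–H is far more acidic than the ketone α-hydrogens, and its sodium enolate is alkylated by the primary iodide (SN2), forming the C8–C9 bond without touching the existing stereocentre.

Step 5
Reactants: 7 dimethyl 2-(4-azidobutyl)-2-[(3S)-5-oxohexan-3-yl]propanedioate
Product: 8 methyl (2S)-1-(4-azidobutyl)-2-ethyl-4,6-dioxocyclohexane-1-carboxylate (both epimers at the quaternary carbon)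
Conditions: KOtBu (2.2 equiv), THF, 0 °C to rt; then aq. HCl
Reagents that add atoms: none
Why: Intramolecular Claisen condensation in which the methyl-ketone enolate attacks one ester group (6-exo-trig) and closes ring B through the C1–C9a bond, made irreversible by deprotonation of the 1,3-dione and run cold in an aprotic solvent so that ring closure outruns retro-Michael erosion of the C10 centre; the new quaternary centre forms as a mixture that is removed in step 6.

Step 6
Reactants: 8 methyl (2S)-1-(4-azidobutyl)-2-ethyl-4,6-dioxocyclohexane-1-carboxylate
Product: 10 (4R,5S)-4-(4-azidobutyl)-5-ethylcyclohexane-1,3-dione, via keto acid 9 (not isolated)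
Conditions: 2 M NaOH, MeOH/H2O, 60 °C; then 6 M HCl to pH 1, 70 °C
Reagents that add atoms: none
Why: Saponification of the β-keto ester and acid-promoted decarboxylation through the C9a=C9 enol, followed by acid-catalysed enolisation at C9, should place the azidobutyl chain trans to the neighbouring ethyl group under thermodynamic control, and the alkyl azide tolerates aqueous base and dilute acid.

Step 7
Reactants: 11 (5R)-5-(hydroxymethyl)dihydrofuran-2(3H)-one
Product: 12 (5R)-5-[(triphenylmethoxy)methyl]dihydrofuran-2(3H)-one
Conditions: Ph3CCl, Et3N, DMAP (cat.), CH2Cl2, rt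
Reagents that add atoms: trityl chloride, ClC(c1ccccc1)(c1ccccc1)c1ccccc1
Why: Tritylation of the primary alcohol installs the bulky ether that shields one face of the lactone enolate in the next step.

Step 8
Reactants: 12 (5R)-5-[(triphenylmethoxy)methyl]dihydrofuran-2(3H)-one
Product: 13 (3S,5R)-3-methyl-5-[(triphenylmethoxy)methyl]dihydrofuran-2(3H)-one
Conditions: LiN(iPr)2 (LDA), THF, −78 °C; then MeI, −78 °C
Reagents that add atoms: iodomethane, CI
Why: Alkylation of the lithium lactone enolate takes place on the ring face opposite the trityloxymethyl group, a well-established trans-selective enolate methylation that sets the future C20 relative to C18.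

Step 9
Reactants: 13 (3S,5R)-3-methyl-5-[(triphenylmethoxy)methyl]dihydrofuran-2(3H)-one
Product: 14 (3S,5R)-5-(hydroxymethyl)-3-methyldihydrofuran-2(3H)-one
Conditions: AcOH/H2O 4:1, 50 °C
Reagents that add atoms: none
Why: Acid-catalysed solvolysis of the trityl ether through the trityl cation leaves the lactone and both stereocentres untouched.

Step 10
Reactants: 14 (3S,5R)-5-(hydroxymethyl)-3-methyldihydrofuran-2(3H)-one
Product: 15 (2R,4S)-4-methyl-5-oxotetrahydrofuran-2-carboxylic acid
Conditions: TEMPO (20 mol %), PhI(OAc)2 (2.2 equiv), MeCN/H2O 1:1, rt
Reagents that add atoms: water, O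
Why: Oxoammonium-mediated oxidation of the primary alcohol through the aldehyde hydrate to the carboxylic acid runs under nearly neutral conditions and is not expected to epimerise the α-oxygenated centre.

Step 11
Reactants: 15 (2R,4S)-4-methyl-5-oxotetrahydrofuran-2-carboxylic acid
Product: 16 (2R,4S)-4-methyl-5-oxotetrahydrofuran-2-carbonyl chloride
Conditions: (COCl)2, DMF (cat.), CH2Cl2, 0 °C to rt; evaporated and used crude
Reagents that add atoms: oxalyl chloride, ClC(=O)C(Cl)=O
Why: Standard acid chloride formation through the Vilsmeier-type chloroiminium species, with no base present to enolise the centre next to the carbonyl.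

Step 12
Reactants: 16 (2R,4S)-4-methyl-5-oxotetrahydrofuran-2-carbonyl chloride
Product: 17 (3S,5R)-5-(diazoacetyl)-3-methyldihydrofuran-2(3H)-one
Conditions: Me3SiCHN2 (2 equiv), THF/MeCN 1:1, 0 °C
Reagents that add atoms: (trimethylsilyl)diazomethane, C[Si](C)(C)C=[N+]=[N-]
Why: C-Acylation of the diazoalkane with loss of the silyl group (first stage of an Arndt–Eistert-type sequence) gives the diazomethyl ketone and brings in the carbon that becomes pyrrole C2.

Step 13
Reactants: 17 (3S,5R)-5-(diazoacetyl)-3-methyldihydrofuran-2(3H)-one
Product: 18 (3S,5R)-5-(bromoacetyl)-3-methyldihydrofuran-2(3H)-one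
Conditions: 48 % aq. HBr, Et2O, 0 °C
Reagents that add atoms: hydrogen bromide, Br
Why: C-Protonation of the diazo ketone and SN2 displacement of N2 by bromide is the standard route to a bromomethyl ketone, and brief contact with cold acid should not affect the lactone.

Step 14
Reactants: 10 (4R,5S)-4-(4-azidobutyl)-5-ethylcyclohexane-1,3-dione; 18 (3S,5R)-5-(bromoacetyl)-3-methyldihydrofuran-2(3H)-one
Product: 19 (4R,5S)-4-(4-azidobutyl)-5-ethyl-2-{2-[(2R,4S)-4-methyl-5-oxotetrahydrofuran-2-yl]-2-oxoethyl}cyclohexane-1,3-dione
Conditions: K2CO3, CHCl3, rt
Reagents that add atoms: none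
Why: C-Alkylation of the soft potassium enolate of the cyclic 1,3-dione at its central carbon by the reactive α-bromo ketone forms the C1–C2 bond, and the weak heterogeneous base should enolise neither the ketone next to C18 nor the lactone at C20.

Step 15
Reactants: 19 (4R,5S)-4-(4-azidobutyl)-5-ethyl-2-{2-[(2R,4S)-4-methyl-5-oxotetrahydrofuran-2-yl]-2-oxoethyl}cyclohexane-1,3-dione
Product: 22 tricyclic pyrrole ketone (azepine, pyrrole and ring B with C12=O and C11H2; C9–C8 bond and C10 ethyl trans; 18R,20S lactone on C3), via amino triketone 20 (not isolated), via bicyclic enaminone 21 (not isolated)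
Conditions: PMe3, THF, rt, then H2O; then AcOH, PhMe, 80 °C, 0.005 M, 4 Å MS
Reagents that add atoms: none
Why: Staudinger reduction frees the primary amine, which under acetic acid condenses with the nearer ring carbonyl C9a to the seven-membered vinylogous amide and then acts as the nitrogen of a Paal–Knorr cyclodehydration onto the side-chain ketone of the 1,4-dicarbonyl unit C9a–C1–C2–C3; this closure passes through a hemiaminal and not an enamine towards C18, so C18 should be kept, while C9 can only equilibrate towards the trans arrangement it already has.

Step 16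
Reactants: 22 tricyclic pyrrole ketone
Product: 23 dienyl triflate (C11=C12 enol triflate of 22, TfO on C12)
Conditions: Tf2O, 2,6-di-tert-butyl-4-methylpyridine, CH2Cl2, −78 to 0 °C
Reagents that add atoms: triflic anhydride, O=S(=O)(OS(=O)(=O)C(F)(F)F)C(F)(F)F
Why: O-Sulfonylation of the vinylogous amide carbonyl gives a triflyloxy azafulvenium ion that the hindered pyridine deprotonates at C11, which restores the pyrrole; this ketone-to-vinyl-triflate conversion avoids the strong base that would epimerise C20.

Step 17
Reactants: 23 dienyl triflate
Product: 24 tricyclic 11,12-alkene (6,7-dihydroindole-type 3-vinylpyrrole)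
Conditions: Pd(OAc)2 (5 mol %), PPh3 (10 mol %), Bu3N, HCO2H, DMF, 60 °C, degassed; filtered through basic alumina under Ar and used at once
Reagents that add atoms: none
Why: Formate reduction of an enol triflate: zerovalent palladium (formed from Pd(OAc)2 and PPh3) inserts into the vinyl C–O bond, formate exchange and loss of CO2 give the palladium hydride, and reductive elimination delivers the alkene in a buffered, oxygen-free medium suited to the acid- and air-sensitive product.

Step 18
Reactants: 24 tricyclic 11,12-alkene; 25 2-chloropropanoyl chloride (racemic)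
Product: 27 cis-fused 13-chloro-13-methylcyclobutanone (C14=O on C11, C13 on C12, both new bonds anti to the C10 ethyl; major epimer with Cl exo and Me endo), via methylchloroketene 26 (not isolated)
Conditions: Et3N (4 equiv), CH2Cl2/hexane, rt, 25 (3 equiv) added by syringe pump over several hours, Ar, dark
Reagents that add atoms: none
Why: Triethylamine dehydrochlorinates 25 to methylchloroketene 26, which is held at low concentration and adds to the C11=C12 alkene in an asynchronous [2+2] cycloaddition: the nucleophilic terminus C11 of the N–C9a=C1–C12=C11 dienamine bonds to the electrophilic central ketene carbon C14, and the developing enolate carbon C13 then closes onto C12, whose positive charge is stabilised as a pyrrol-3-ylmethyl cation. The closest known reaction type is the cycloaddition of dichloro- and chloro(alkyl)ketenes to aryl-conjugated ring alkenes such as indene and 1,2-dihydronaphthalene and to cyclic dienes, which shows the same orientation with the carbonyl carbon on the non-benzylic alkene carbon. The cyclobutanone is the only ring closed, by intermolecular cycloaddition in which the C11–C14 and C12–C13 bonds form on the same face of the alkene, so the four-membered ring must be cis-fused to ring B. C11 and C12 are set together by this suprafacial addition and their absolute sense by the allylic C10 ethyl group, which shields its own face at C11 where the first bond forms; C13 should form mainly with methyl endo (cis to C1) but is reset in step 20, so its configuration does not matter. The step needs regioselectivity, which the dienamine polarisation provides, facial selectivity, which the C10 substituent provides, and chemoselectivity for the alkene over the pyrrole, which follows because both pyrrole α-positions are substituted and a non-enolisable ketene acylates the remaining hindered C2–H only slowly.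

Step 19
Reactants: 27 cis-fused 13-chloro-13-methylcyclobutanone
Product: 28 13-chloro-13-methyl ring-B lactone (O on C11, cis-fused)
Conditions: 30 % aq. H2O2, CF3CH2OH, 0 °C to rt; aq. Na2S2O3 quench
Reagents that add atoms: hydrogen peroxide, OO
Why: Baeyer–Villiger oxidation in which peroxide activated by the fluorinated alcohol adds to the strained ketone and the non-chlorinated C11 migrates to oxygen with retention (the α-chloro carbon migrates poorly), so oxygen enters between C14 and C11; the fast strain-driven addition and the absence of a peracid should spare the pyrrole.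

Step 20
Reactants: 28 13-chloro-13-methyl ring-B lactone
Product: 29 target CNP0232452.4 (9R,10R,11S,12R,13R,18R,20S in the atom labels above)
Conditions: Zn dust, AcOH/THF 1:4, 0 °C to rt; neutral work-up, no base
Reagents that add atoms: none
Why: Reductive dehalogenation of the α-chloro lactone gives a zinc enolate planar at C13 that acetic acid should protonate from the convex face of the cis-fused bicycle (the face of the C11 and C12 hydrogens), which leaves the methyl group cis to C1 as in the target and makes both C13 chloro epimers converge, the base-free work-up guarding against epimerisation to the more stable arrangement.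

**Compound list**

1 | (E)-hex-3-en-2-one | CC/C=C/C(C)=O | starting material
2 | dimethyl malonate | COC(=O)CC(=O)OC | starting material
3 | dimethyl 2-[(3S)-5-oxohexan-3-yl]propanedioate | CC[C@@H](CC(C)=O)C(C(=O)OC)C(=O)OC | intermediate
4 | 1-bromo-4-chlorobutane | ClCCCCBr | starting material
5 | 1-azido-4-chlorobutane | [N-]=[N+]=NCCCCCl | intermediate
6 | 1-azido-4-iodobutane | [N-]=[N+]=NCCCCI | intermediate
7 | dimethyl 2-(4-azidobutyl)-2-[(3S)-5-oxohexan-3-yl]propanedioate | CC[C@@H](CC(C)=O)C(CCCCN=[N+]=[N-])(C(=O)OC)C(=O)OC | intermediate
8 | methyl (2S)-1-(4-azidobutyl)-2-ethyl-4,6-dioxocyclohexane-1-carboxylate, epimers at C1 | CC[C@H]1CC(=O)CC(=O)C1(CCCCN=[N+]=[N-])C(=O)OC | intermediate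
9 | (2S)-1-(4-azidobutyl)-2-ethyl-4,6-dioxocyclohexane-1-carboxylic acid, formed in situ | CC[C@H]1CC(=O)CC(=O)C1(CCCCN=[N+]=[N-])C(O)=O | intermediate
10 | (4R,5S)-4-(4-azidobutyl)-5-ethylcyclohexane-1,3-dione (trans) | CC[C@H]1CC(=O)CC(=O)[C@@H]1CCCCN=[N+]=[N-] | intermediate
11 | (5R)-5-(hydroxymethyl)dihydrofuran-2(3H)-one | OC[C@H]1CCC(=O)O1 | starting material
12 | (5R)-5-[(triphenylmethoxy)methyl]dihydrofuran-2(3H)-one | C(OC[C@H]1CCC(=O)O1)(c1ccccc1)(c1ccccc1)c1ccccc1 | intermediate
13 | (3S,5R)-3-methyl-5-[(triphenylmethoxy)methyl]dihydrofuran-2(3H)-one | C(OC[C@H]1C[C@H](C)C(=O)O1)(c1ccccc1)(c1ccccc1)c1ccccc1 | intermediate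
14 | (3S,5R)-5-(hydroxymethyl)-3-methyldihydrofuran-2(3H)-one | OC[C@H]1C[C@H](C)C(=O)O1 | intermediate
15 | (2R,4S)-4-methyl-5-oxotetrahydrofuran-2-carboxylic acid | OC(=O)[C@H]1C[C@H](C)C(=O)O1 | intermediate
16 | (2R,4S)-4-methyl-5-oxotetrahydrofuran-2-carbonyl chloride | ClC(=O)[C@H]1C[C@H](C)C(=O)O1 | intermediate
17 | (3S,5R)-5-(diazoacetyl)-3-methyldihydrofuran-2(3H)-one | [N-]=[N+]=CC(=O)[C@H]1C[C@H](C)C(=O)O1 | intermediate
18 | (3S,5R)-5-(bromoacetyl)-3-methyldihydrofuran-2(3H)-one | BrCC(=O)[C@H]1C[C@H](C)C(=O)O1 | intermediate
19 | (4R,5S)-4-(4-azidobutyl)-5-ethyl-2-{2-[(2R,4S)-4-methyl-5-oxotetrahydrofuran-2-yl]-2-oxoethyl}cyclohexane-1,3-dione | CC[C@H]1CC(=O)C(CC(=O)[C@H]2C[C@H](C)C(=O)O2)C(=O)[C@@H]1CCCCN=[N+]=[N-] | intermediate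
20 | amino triketone (4-aminobutyl analogue of 19), formed in situ | CC[C@H]1CC(=O)C(CC(=O)[C@H]2C[C@H](C)C(=O)O2)C(=O)[C@@H]1CCCCN | intermediate
21 | bicyclic enaminone (azepine-fused vinylogous amide N–C9a=C1–C12=O with the 2-oxo-2-lactonylethyl chain on C1), formed in situ | CC[C@H]1CC(=O)C(CC(=O)[C@H]2C[C@H](C)C(=O)O2)=C2NCCCC[C@H]12 | intermediate
22 | tricyclic pyrrole ketone (C12=O) | CC[C@H]1CC(=O)c2cc([C@H]3C[C@H](C)C(=O)O3)n3c2[C@@H]1CCCC3 | intermediate
23 | dienyl triflate (C11=C12, TfO on C12) | CC[C@H]1C=C(OS(=O)(=O)C(F)(F)F)c2cc([C@H]3C[C@H](C)C(=O)O3)n3c2[C@@H]1CCCC3 | intermediate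
24 | tricyclic 11,12-alkene | CC[C@H]1C=Cc2cc([C@H]3C[C@H](C)C(=O)O3)n3c2[C@@H]1CCCC3 | intermediate
25 | 2-chloropropanoyl chloride (racemic) | CC(Cl)C(Cl)=O | starting material
26 | methylchloroketene, formed in situ | CC(Cl)=C=O | intermediate
27 | cis-fused 13-chloro-13-methylcyclobutanone (major C13 epimer drawn) | CC[C@H]1[C@@H]2C(=O)[C@@](C)(Cl)[C@@H]2c2cc([C@H]3C[C@H](C)C(=O)O3)n3c2[C@@H]1CCCC3 | intermediate
28 | 13-chloro-13-methyl ring-B lactone | CC[C@H]1[C@@H]2OC(=O)[C@@](C)(Cl)[C@@H]2c2cc([C@H]3C[C@H](C)C(=O)O3)n3c2[C@@H]1CCCC3 | intermediate
29 | CNP0232452.4 | CC[C@H]1[C@@H]2OC(=O)[C@H](C)[C@@H]2c2cc([C@H]3C[C@H](C)C(=O)O3)n3c2[C@@H]1CCCC3 | target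

**Count and risks**

Total: 20 steps. Longest linear sequence: 14 steps (11 to 29, steps 7 to 20).

Step 18 (ketene cycloaddition). What may go wrong: the ketene dimerises or acylates the pyrrole faster than it adds to the alkene, the alkene oligomerises in the presence of the ammonium salt, or the two alkene faces are not distinguished well enough. The fallback sets out from 24 and comes back at 27. The far more electrophilic dichloroketene (Cl2CHCOCl, Et3N, hexane/CH2Cl2, 0 °C) is used for the [2+2] step and should give, with the same orientation, the gem-dichlorocyclobutanone F1. Chlorine–metal exchange with Me2CuLi (THF, −78 °C) then gives the α-chloro enolate, which is C-methylated with MeI/HMPA to 27 as a mixture of C13 epimers; both serve in steps 19 and 20. The methyl group thus comes from an enolate alkylation instead of from the ketene. This fallback answers low reactivity, not facial selectivity; face isomers would have to be separated at F1 or 27.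

Step 16 (enol triflate). What may go wrong: electrophilic attack of Tf2O on the pyrrole ring, proton loss from C9 instead of C11, or decomposition of the triflate on isolation. The fallback sets out from 22 and comes back at 24, bypassing 23. The ketone is reduced with NaBH4/CeCl3·7H2O (MeOH, 0 °C, where the lactone should not react) to the C12 alcohol F2 (either epimer). Acid-catalysed dehydration (pyridinium p-toluenesulfonate cat., 4 Å MS, CH2Cl2, 0 °C, quenched with Et3N) then passes through the pyrrole-stabilised azafulvenium cation at C12 and loses the C11 proton to give 24.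

Step 15 (tethered double condensation). What may go wrong: intermolecular condensation of the freed amine with the reactive side-chain ketone of a second molecule, cyclodehydration of the 1,4-dicarbonyl unit to a furan, or epimerisation next to the side-chain ketone. The fallback sets out from 10 (with 18) and comes back at 21, which closes to 22 as in step 15; the order of ring formation is reversed and 19 is bypassed. Staudinger reduction of 10 (PMe3, THF, then H2O) gives the amino dione F3, which has no competing ketone. Warming with AcOH in toluene should close it to the bicyclic secondary enaminone F4. Hantzsch-type annulation of F4 with 18 (NaHCO3, MeCN, 60 °C) proceeds by C-alkylation of the enaminone at C1 to 21 and on to 22 by the same nitrogen-to-ketone cyclodehydration.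

Further compounds
F1 | step 18 | cis-fused 13,13-dichlorocyclobutanone (C14=O on C11, CCl2 on C12) | CC[C@H]1[C@@H]2C(=O)C(Cl)(Cl)[C@@H]2c2cc([C@H]3C[C@H](C)C(=O)O3)n3c2[C@@H]1CCCC3
F2 | step 16 | C12 alcohol of the tricyclic pyrrole (epimers at C12) | CC[C@H]1CC(O)c2cc([C@H]3C[C@H](C)C(=O)O3)n3c2[C@@H]1CCCC3
F3 | step 15 | (4R,5S)-4-(4-aminobutyl)-5-ethylcyclohexane-1,3-dione | CC[C@H]1CC(=O)CC(=O)[C@@H]1CCCCN
F4 | step 15 | (5aR,6S)-6-ethyl-1,2,3,4,5,5a,6,7-octahydro-8H-1-benzazepin-8-one | CC[C@H]1CC(=O)C=C2NCCCC[C@H]12
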